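**Retrosynthetic overview**
- Agehoustin E ⇒ 5,6,7,8,2',4',5'-heptamethoxyflavone, by chelation-controlled cleavage of the peri 5-OMe only (last step).
- Heptamethoxyflavone ⇒ 2'-hydroxychalcone, by oxidative closure of the γ-pyrone (O1–C2 bond, then C2=C3).
- Chalcone ⇒ 2'-hydroxy-3',4',5',6'-tetramethoxyacetophenone (A ring, all oxygens in place) + 2,4,5-trimethoxybenzaldehyde (B ring), by Claisen–Schmidt disconnection.
- Ring order: A and B rings are bought; the C ring is the only ring formed (step 2).

Assumption: the target has no stereocentre and no stable stereoaxis, so "single enantiomer" needs no stereocontrol; both starting materials are taken as catalogue chemicals.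

**Step 1**
Reactants: 1 2'-hydroxy-3',4',5',6'-tetramethoxyacetophenone; 2 2,4,5-trimethoxybenzaldehyde
Product: 4 (E)-1-(2-hydroxy-3,4,5,6-tetramethoxyphenyl)-3-(2,4,5-trimethoxyphenyl)prop-2-en-1-one, via racemic aldol adduct 3 (not isolated)
Conditions: KOH (50% aq., 5 equiv), EtOH, rt, 48 h; then 1 M HCl
Reagents that add atoms: none
Why: Claisen–Schmidt (crossed aldol) condensation, in which the methyl ketone enolate adds to the non-enolisable aldehyde and E1cB dehydration of the aldol gives the conjugated, thermodynamically favoured E-enone, so no stereocentre remains.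

**Step 2**
Reactants: 4 (E)-1-(2-hydroxy-3,4,5,6-tetramethoxyphenyl)-3-(2,4,5-trimethoxyphenyl)prop-2-en-1-one
Product: 6 heptamethoxyflavone [5,6,7,8-tetramethoxy-2-(2,4,5-trimethoxyphenyl)-4H-chromen-4-one], via racemic flavanone 5 (not isolated)
Conditions: I2 (10 mol %), DMSO, 130 °C, 3 h; then aq. Na2S2O3
Reagents that add atoms: none
Why: Iodine-catalysed oxidative cyclisation, in which 6-endo oxa-Michael closure of the 2'-phenol gives the flavanone and iodine dehydrogenates it to the aromatic γ-pyrone while DMSO acts as terminal oxidant, which also erases the transient C2 stereocentre.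

**Step 3**
Reactants: 6 heptamethoxyflavone [5,6,7,8-tetramethoxy-2-(2,4,5-trimethoxyphenyl)-4H-chromen-4-one]
Product: 8 Agehoustin E [5-hydroxy-6,7,8-trimethoxy-2-(2,4,5-trimethoxyphenyl)-4H-chromen-4-one], via dichloroboron chelate 7 (not isolated)
Conditions: BCl3 (1.5 equiv, 1 M in CH2Cl2), CH2Cl2, −10 → 0 °C, 1 h; then H2O/1 M HCl, rt
Reagents that add atoms: none
Why: Chelation-controlled Lewis-acid ether cleavage, in which BCl3 bridges the C4 carbonyl and the peri 5-OMe oxygen, chloride removes that methyl by SN2, and the six-membered boron chelate is hydrolysed on work-up, while the six non-chelating OMe groups survive at ≤0 °C.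

**Compound list**
1 | 2'-hydroxy-3',4',5',6'-tetramethoxyacetophenone [1-(2-hydroxy-3,4,5,6-tetramethoxyphenyl)ethan-1-one] | CC(=O)c1c(O)c(OC)c(OC)c(OC)c1OC | starting material
2 | 2,4,5-trimethoxybenzaldehyde | COc1cc(OC)c(C=O)cc1OC | starting material
3 | racemic aldol adduct, 3-hydroxy-1-(2-hydroxy-3,4,5,6-tetramethoxyphenyl)-3-(2,4,5-trimethoxyphenyl)propan-1-one | COc1cc(OC)c(C(O)CC(=O)c2c(O)c(OC)c(OC)c(OC)c2OC)cc1OC | intermediate
4 | (E)-1-(2-hydroxy-3,4,5,6-tetramethoxyphenyl)-3-(2,4,5-trimethoxyphenyl)prop-2-en-1-one (chalcone) | COc1cc(OC)c(/C=C/C(=O)c2c(O)c(OC)c(OC)c(OC)c2OC)cc1OC | intermediate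
5 | racemic flavanone, 5,6,7,8-tetramethoxy-2-(2,4,5-trimethoxyphenyl)chroman-4-one | COc1cc(OC)c(C2CC(=O)c3c(OC)c(OC)c(OC)c(OC)c3O2)cc1OC | intermediate
6 | heptamethoxyflavone, 5,6,7,8-tetramethoxy-2-(2,4,5-trimethoxyphenyl)-4H-chromen-4-one | COc1cc(OC)c(-c2cc(=O)c3c(OC)c(OC)c(OC)c(OC)c3o2)cc1OC | intermediate
7 | dichloroboron chelate, 5-(dichloroboryloxy)-6,7,8-trimethoxy-2-(2,4,5-trimethoxyphenyl)-4H-chromen-4-one (C4=O→B dative bond not drawn) | COc1cc(OC)c(-c2cc(=O)c3c(OB(Cl)Cl)c(OC)c(OC)c(OC)c3o2)cc1OC | intermediate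
8 | Agehoustin E, 5-hydroxy-6,7,8-trimethoxy-2-(2,4,5-trimethoxyphenyl)-4H-chromen-4-one | COc1cc(OC)c(-c2cc(=O)c3c(O)c(OC)c(OC)c(OC)c3o2)cc1OC | target

**Totals**
Total step count: 3. Longest linear sequence: 3 steps (1 → 4 → 6 → 8).

**Steps most likely to fail, and fallbacks**

Step 1 (Claisen–Schmidt). The ketone is di-ortho-substituted and present as an electron-rich phenoxide, and the aldehyde is deactivated by three methoxy groups, so the condensation can be slow or incomplete. Any flavanone 5 formed early is harmless, because step 2 converts it as well. The fallback sets out from 1 and comes back at 6, replacing the aldol and the oxidation by a Baker–Venkataraman sequence. Compound 1 is O-acylated with commercial 2,4,5-trimethoxybenzoyl chloride (pyridine, DMAP, 60 °C) to give 2-acetyl-3,4,5,6-tetramethoxyphenyl 2,4,5-trimethoxybenzoate F1. KOH in pyridine at 50 °C (or LiHMDS in THF) then shifts the aroyl group from O to the enolate carbon, giving 1-(2-hydroxy-3,4,5,6-tetramethoxyphenyl)-3-(2,4,5-trimethoxyphenyl)propane-1,3-dione F2. Cyclodehydration with catalytic H2SO4 in AcOH at 90 °C closes the pyranone to 6.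

Step 2 (I2/DMSO oxidative cyclisation). Risks are iodination of the very electron-rich 2,4,5-trimethoxyphenyl ring and aurone by-products. HI-induced loss of the 5-methyl is also possible but harmless, since it only gives 8 early. The fallback sets out from 4 and comes back at 6 by a halogen-free, stepwise route. NaOAc in refluxing EtOH closes the ring by oxa-Michael addition and flavanone 5 is isolated. DDQ in refluxing dioxane then dehydrogenates C2–C3 to give 6. This fallback makes no compound outside the list (entry F0).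

Step 3 (selective 5-O-demethylation). Risks are a second cleavage at the neighbouring 6-OMe once the 5-O–boron chelate has formed, and a boron chelate that resists hydrolysis. The fallback sets out from 4 and comes back at 8 by moving the demethylation ahead of ring closure. BCl3 (3 equiv, CH2Cl2, 0 °C → rt) cleaves the only carbonyl-flanking methoxy group of 4 and forms in the flask (E)-1-[2,6-bis(dichloroboryloxy)-3,4,5-trimethoxyphenyl]-3-(2,4,5-trimethoxyphenyl)prop-2-en-1-one F3. Aqueous work-up gives (E)-1-(2,6-dihydroxy-3,4,5-trimethoxyphenyl)-3-(2,4,5-trimethoxyphenyl)prop-2-en-1-one F4. I2 (10 mol %) in DMSO at 130 °C then cyclises either of the two equivalent phenols, through racemic 5-hydroxy-6,7,8-trimethoxy-2-(2,4,5-trimethoxyphenyl)chroman-4-one F5 formed in the flask, and delivers 8 directly with the 5-OH already free.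

**Further compounds**
F1 | step 1 | 2-acetyl-3,4,5,6-tetramethoxyphenyl 2,4,5-trimethoxybenzoate | CC(=O)c1c(OC(=O)c2cc(OC)c(OC)cc2OC)c(OC)c(OC)c(OC)c1OC
F2 | step 1 | 1-(2-hydroxy-3,4,5,6-tetramethoxyphenyl)-3-(2,4,5-trimethoxyphenyl)propane-1,3-dione | COc1cc(OC)c(C(=O)CC(=O)c2c(O)c(OC)c(OC)c(OC)c2OC)cc1OC
F0 | step 2 | none | none
F3 | step 3 | (E)-1-[2,6-bis(dichloroboryloxy)-3,4,5-trimethoxyphenyl]-3-(2,4,5-trimethoxyphenyl)prop-2-en-1-one | COc1cc(OC)c(/C=C/C(=O)c2c(OB(Cl)Cl)c(OC)c(OC)c(OC)c2OB(Cl)Cl)cc1OC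
F4 | step 3 | (E)-1-(2,6-dihydroxy-3,4,5-trimethoxyphenyl)-3-(2,4,5-trimethoxyphenyl)prop-2-en-1-one | COc1cc(OC)c(/C=C/C(=O)c2c(O)c(OC)c(OC)c(OC)c2O)cc1OC
F5 | step 3 | racemic 5-hydroxy-6,7,8-trimethoxy-2-(2,4,5-trimethoxyphenyl)chroman-4-one | COc1cc(OC)c(C2CC(=O)c3c(O)c(OC)c(OC)c(OC)c3O2)cc1OC
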